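## Retrosynthetic overview

1. Target ⇒ (ester C–O, tigloyl chloride; O–Si) the C‑3 ketol ⇒ (C–C(=O)–C, carbonylative Stille coupling of an enol triflate with an (E)-vinylstannane) a 4‑acetyl‑3‑hydroxy‑1‑methyl‑7‑oxabicyclo[4.1.0]heptan‑2‑one.
2. That acetyl ketol ⇒ (ring bond C3–C4, D‑proline‑catalysed 6‑enolexo aldol) an open‑chain epoxy 2‑oxoaldehyde carrying a methyl ketone. This closes the six‑membered carbocycle as the last ring; the oxirane is already in place.
3. Enabling feature (numbering of 7‑oxabicyclo[4.1.0]heptan‑2‑one: C‑1 methyl‑bearing oxirane carbon, C‑2 ketone, C‑3 carbinol, C‑4 side‑chain carbon, C‑6 oxirane CH): carbinol C‑3 and the exocyclic sp2 carbon on C‑4 are 1,3‑related, an aldol retron across C3–C4 once that exocyclic carbon is a ketone. C‑3 is then the aldehyde carbon of a 2‑oxoaldehyde that cannot enolise, because C‑1 is the fully substituted oxirane carbon.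
4. Tricarbonyl ⇒ (double ozonolysis) isopropenyl/isobutenyl epoxy enone ⇒ epoxy aldehyde + isobutenyl Grignard ⇒ (Sharpless epoxidation) (2Z)-2,6‑dimethylhepta‑2,6‑dien‑1‑ol ⇒ (Negishi) (2Z)-3‑iodo‑2‑methylprop‑2‑en‑1‑ol + 4‑bromo‑2‑methylbut‑1‑ene.
5. Ring order: oxirane (step 3), then the cyclohexanone (step 8).

Key step: step 8

Remark: the tricarbonyl compound 12 is assumed to be usable crude (partly as its aldehyde hydrate), and the carbinol centre of 10 is deliberately left as an epimer mixture because step 6 oxidises it.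

## Route

Step 1
Reactants: 1 prop-2-yn-1-ol
Product: 3 (2Z)-3-iodo-2-methylprop-2-en-1-ol, via cyclic alkenylmagnesium alkoxide 2 (not isolated)
Conditions: MeMgBr (3 equiv), CuI (10 mol%), THF, 0 °C → rt; then I2, −10 → 0 °C; aq. NH4Cl
Reagents that add atoms: methylmagnesium bromide C[Mg]Br; iodine II
Why: Copper-catalysed anti-carbomagnesiation of the propargylic alkoxide puts magnesium cis to the CH2O group in a five-membered chelate, and iodinolysis with retention should give the Z-iodide only.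

Step 2
Reactants: 3 (2Z)-3-iodo-2-methylprop-2-en-1-ol; 4 4-bromo-2-methylbut-1-ene
Product: 6 (2Z)-2,6-dimethylhepta-2,6-dien-1-ol, via alkylzinc bromide 5 (not isolated)
Conditions: Zn dust, I2 (5 mol%), DMA, 70 °C; then 3, PdCl2(dppf) (3 mol%), THF/DMA, 40 °C
Reagents that add atoms: none
Why: Negishi sp2–sp3 coupling should proceed with retention of the alkenyl iodide geometry, and alkylzinc halides tolerate the free hydroxyl.

Step 3
Reactants: 6 (2Z)-2,6-dimethylhepta-2,6-dien-1-ol
Product: 7 [(2R,3S)-2-methyl-3-(3-methylbut-3-en-1-yl)oxiran-2-yl]methanol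
Conditions: Ti(OiPr)4 (10 mol%), D-(−)-diethyl tartrate (14 mol%), t-BuOOH, 4 Å MS, CH2Cl2, −20 °C
Reagents that add atoms: tert-butyl hydroperoxide CC(C)(C)OO
Why: Sharpless asymmetric epoxidation touches only the allylic alkene, and D-(−)-tartrate (the opposite of the ligand that converts nerol into its 2S,3R epoxide) should deliver oxygen to the face that gives the 2R,3S epoxide, which sets C-1 and C-6 of the target.

Step 4
Reactants: 7 [(2R,3S)-2-methyl-3-(3-methylbut-3-en-1-yl)oxiran-2-yl]methanol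
Product: 8 (2S,3S)-2-methyl-3-(3-methylbut-3-en-1-yl)oxirane-2-carbaldehyde
Conditions: Dess–Martin periodinane, pyridine, CH2Cl2, 0 °C → rt
Reagents that add atoms: none
Why: Dess–Martin oxidation of a primary epoxy alcohol under buffered conditions should give the aldehyde, whose α-carbon is quaternary and cannot epimerise.

Step 5
Reactants: 8 (2S,3S)-2-methyl-3-(3-methylbut-3-en-1-yl)oxirane-2-carbaldehyde; 9 bromo(2-methylprop-1-en-1-yl)magnesium
Product: 10 3-methyl-1-[(2R,3S)-2-methyl-3-(3-methylbut-3-en-1-yl)oxiran-2-yl]but-2-en-1-ol (both C-1 epimers)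
Conditions: THF, −78 °C; aq. NH4Cl
Reagents that add atoms: none
Why: Grignard 1,2-addition to the aldehyde is faster than epoxide opening at −78 °C, and the new carbinol centre needs no control because step 6 removes it.

Step 6
Reactants: 10 3-methyl-1-[(2R,3S)-2-methyl-3-(3-methylbut-3-en-1-yl)oxiran-2-yl]but-2-en-1-ol
Product: 11 3-methyl-1-[(2S,3S)-2-methyl-3-(3-methylbut-3-en-1-yl)oxiran-2-yl]but-2-en-1-one
Conditions: Dess–Martin periodinane, pyridine, CH2Cl2, 0 °C → rt
Reagents that add atoms: none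
Why: Dess–Martin oxidation of the allylic alcohol should give the enone and converge both carbinol epimers.

Step 7
Reactants: 11 3-methyl-1-[(2S,3S)-2-methyl-3-(3-methylbut-3-en-1-yl)oxiran-2-yl]but-2-en-1-one
Product: 12 2-[(2S,3S)-2-methyl-3-(3-oxobutyl)oxiran-2-yl]-2-oxoacetaldehyde
Conditions: O3, CH2Cl2, −78 °C; then Me2S, −78 °C → rt; used crude
Reagents that add atoms: ozone [O-][O+]=O
Why: Ozonolysis with reductive work-up should cleave both C=C bonds, the isopropenyl group to the methyl ketone and the enone to the 2-oxoaldehyde, while the oxirane is inert to ozone.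

Step 8
Reactants: 12 2-[(2S,3S)-2-methyl-3-(3-oxobutyl)oxiran-2-yl]-2-oxoacetaldehyde
Product: 14 (1S,3S,4R,6S)-4-acetyl-3-hydroxy-1-methyl-7-oxabicyclo[4.1.0]heptan-2-one, via D-proline enamine 13 (not isolated)
Conditions: D-proline (30 mol%), DMSO, rt
Reagents that add atoms: none
Why: The amine condenses with the methyl ketone, the internal (E)-enamine 13 adds through its α-carbon (future C-4) to the aldehyde carbon (future C-3) in a chair-like transition state in which the carboxylic acid hydrogen-bonds to the aldehyde oxygen, and hydrolysis of the iminium releases 14 and the catalyst. The closest known reaction type is the proline-catalysed 6-enolexo aldol cyclisation of dicarbonyl compounds (the enolexo relative of the Hajos–Parrish reaction), together with proline aldol additions of ketones to glyoxal-type acceptors. The carbocycle closes in the 6-(enolexo)-exo-trig mode by forming the C3–C4 bond. Both new stereocentres are set by the catalyst: the anti-enamine, acid-bound arrangement should give the trans (anti) aldol with acetyl and hydroxyl equatorial, and (R)-proline is the enantiomer that, by the sense known for (S)-proline in ketone–aldehyde aldols, should give 3S,4R; the oxirane centres are remote from the reacting carbons and are not expected to override this. The step needs aldehyde-over-ketone and CH2-over-CH3 selectivity, and the substrate secures both: the aldehyde is the most electrophilic carbonyl and the only one that gives a six-membered ring (the ring ketone would give a five-membered ring, the methyl-side enamine an eight-membered one), and the acceptor cannot enolise because C-1 is the quaternary oxirane carbon.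

Step 9
Reactants: 14 (1S,3S,4R,6S)-4-acetyl-3-hydroxy-1-methyl-7-oxabicyclo[4.1.0]heptan-2-one
Product: 15 (1S,3S,4R,6S)-4-acetyl-1-methyl-3-[(triethylsilyl)oxy]-7-oxabicyclo[4.1.0]heptan-2-one
Conditions: Et3SiCl, imidazole, DMF, 0 °C → rt
Reagents that add atoms: chlorotriethylsilane CC[Si](Cl)(CC)CC
Why: Silylation of the secondary ketol hydroxyl blocks retro-aldol and shields the only α-hydrogen of the ring ketone before the base step.

Step 10
Reactants: 15 (1S,3S,4R,6S)-4-acetyl-1-methyl-3-[(triethylsilyl)oxy]-7-oxabicyclo[4.1.0]heptan-2-one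
Product: 17 (1S,3S,4R,6S)-1-methyl-3-[(triethylsilyl)oxy]-4-{1-[(trifluoromethanesulfonyl)oxy]ethenyl}-7-oxabicyclo[4.1.0]heptan-2-one, via potassium enolate 16 (not isolated)
Conditions: KHMDS, THF, −78 °C; then N-(5-chloropyridin-2-yl)bis(trifluoromethanesulfonyl)imide, −78 °C
Reagents that add atoms: N-(5-chloropyridin-2-yl)bis(trifluoromethanesulfonyl)imide O=S(=O)(N(c1ccc(Cl)cn1)S(=O)(=O)C(F)(F)F)C(F)(F)F
Why: Kinetic deprotonation by a bulky amide should take the unhindered acetyl CH3 rather than the tertiary C-4 H or the flanked C-3 H, and O-triflation of that enolate gives the terminal enol triflate.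

Step 11
Reactants: 18 2-methylbut-3-yn-2-ol
Product: 19 (3E)-2-methyl-4-(tributylstannyl)but-3-en-2-ol
Conditions: Bu3SnH, PdCl2(PPh3)2 (2 mol%), THF, 0 °C → rt
Reagents that add atoms: tributyltin hydride CCCC[SnH](CCCC)CCCC
Why: Palladium-catalysed syn-hydrostannation should place tin on the terminal carbon, away from the tertiary carbinol, and so give the E-vinylstannane.

Step 12
Reactants: 17 (1S,3S,4R,6S)-1-methyl-3-[(triethylsilyl)oxy]-4-{1-[(trifluoromethanesulfonyl)oxy]ethenyl}-7-oxabicyclo[4.1.0]heptan-2-one; 19 (3E)-2-methyl-4-(tributylstannyl)but-3-en-2-ol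
Product: 20 (1S,3S,4S,6S)-4-[(4E)-6-hydroxy-6-methyl-3-oxohepta-1,4-dien-2-yl]-1-methyl-3-[(triethylsilyl)oxy]-7-oxabicyclo[4.1.0]heptan-2-one
Conditions: Pd(PPh3)4 (5 mol%), LiCl, CO (1 atm), THF, 50 °C
Reagents that add atoms: carbon monoxide [C-]#[O+]
Why: Carbonylative Stille coupling (oxidative addition of the enol triflate, CO insertion, transmetalation with retention of the E geometry, reductive elimination) should give the cross-conjugated dienone under neutral conditions.

Step 13
Reactants: 20 (1S,3S,4S,6S)-4-[(4E)-6-hydroxy-6-methyl-3-oxohepta-1,4-dien-2-yl]-1-methyl-3-[(triethylsilyl)oxy]-7-oxabicyclo[4.1.0]heptan-2-one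
Product: 21 (1S,3S,4S,6S)-3-hydroxy-4-[(4E)-6-hydroxy-6-methyl-3-oxohepta-1,4-dien-2-yl]-1-methyl-7-oxabicyclo[4.1.0]heptan-2-one
Conditions: HF·pyridine, pyridine, THF, 0 °C
Reagents that add atoms: none
Why: Buffered fluoride cleavage of the triethylsilyl ether should leave the epoxy ketone, the dienone and the tertiary alcohol untouched.

Step 14
Reactants: 21 (1S,3S,4S,6S)-3-hydroxy-4-[(4E)-6-hydroxy-6-methyl-3-oxohepta-1,4-dien-2-yl]-1-methyl-7-oxabicyclo[4.1.0]heptan-2-one; 22 (2E)-2-methylbut-2-enoyl chloride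
Product: 23 (1S,3S,4S,6S)-4-[(4E)-6-hydroxy-6-methyl-3-oxohepta-1,4-dien-2-yl]-1-methyl-2-oxo-7-oxabicyclo[4.1.0]heptan-3-yl (2E)-2-methylbut-2-enoate
Conditions: pyridine, DMAP (cat.), CH2Cl2, 0 °C → rt
Reagents that add atoms: none
Why: Acylation with the acid chloride should take the secondary ketol hydroxyl only, since the tertiary alcohol is unreactive under these conditions, and the E geometry of the tigloyl unit is retained.

## Compound list

1 | prop-2-yn-1-ol | C#CCO | starting material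
2 | 4-methyl-2,5-dihydro-1,2-oxamagnesole (cyclic alkenylmagnesium alkoxide) | CC1=C[Mg]OC1 | intermediate
3 | (2Z)-3-iodo-2-methylprop-2-en-1-ol | OC/C(C)=C\I | intermediate
4 | 4-bromo-2-methylbut-1-ene | C=C(C)CCBr | starting material
5 | bromo(3-methylbut-3-en-1-yl)zinc | C=C(C)CC[Zn]Br | intermediate
6 | (2Z)-2,6-dimethylhepta-2,6-dien-1-ol | C=C(C)CC/C=C(/C)CO | intermediate
7 | [(2R,3S)-2-methyl-3-(3-methylbut-3-en-1-yl)oxiran-2-yl]methanol | C=C(C)CC[C@@H]1O[C@]1(C)CO | intermediate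
8 | (2S,3S)-2-methyl-3-(3-methylbut-3-en-1-yl)oxirane-2-carbaldehyde | C=C(C)CC[C@@H]1O[C@]1(C)C=O | intermediate
9 | bromo(2-methylprop-1-en-1-yl)magnesium | CC(C)=C[Mg]Br | starting material
10 | 3-methyl-1-[(2R,3S)-2-methyl-3-(3-methylbut-3-en-1-yl)oxiran-2-yl]but-2-en-1-ol (both C-1 epimers) | C=C(C)CC[C@@H]1O[C@]1(C)C(O)C=C(C)C | intermediate
11 | 3-methyl-1-[(2S,3S)-2-methyl-3-(3-methylbut-3-en-1-yl)oxiran-2-yl]but-2-en-1-one | C=C(C)CC[C@@H]1O[C@]1(C)C(=O)C=C(C)C | intermediate
12 | 2-[(2S,3S)-2-methyl-3-(3-oxobutyl)oxiran-2-yl]-2-oxoacetaldehyde | CC(=O)CC[C@@H]1O[C@]1(C)C(=O)C=O | intermediate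
13 | (2R)-1-{(2E)-5-[(2S,3S)-3-methyl-3-(2-oxoacetyl)oxiran-2-yl]pent-2-en-2-yl}pyrrolidine-2-carboxylic acid | OC(=O)[C@H]1CCCN1/C(C)=C/CC[C@@H]2O[C@]2(C)C(=O)C=O | intermediate
14 | (1S,3S,4R,6S)-4-acetyl-3-hydroxy-1-methyl-7-oxabicyclo[4.1.0]heptan-2-one | CC(=O)[C@@H]1C[C@@H]2O[C@]2(C)C(=O)[C@H]1O | intermediate
15 | (1S,3S,4R,6S)-4-acetyl-1-methyl-3-[(triethylsilyl)oxy]-7-oxabicyclo[4.1.0]heptan-2-one | CC(=O)[C@@H]1C[C@@H]2O[C@]2(C)C(=O)[C@H]1O[Si](CC)(CC)CC | intermediate
16 | potassium 1-[(1S,3S,4R,6S)-1-methyl-2-oxo-3-[(triethylsilyl)oxy]-7-oxabicyclo[4.1.0]heptan-4-yl]ethen-1-olate | [K+].C=C([O-])[C@@H]1C[C@@H]2O[C@]2(C)C(=O)[C@H]1O[Si](CC)(CC)CC | intermediate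
17 | (1S,3S,4R,6S)-1-methyl-3-[(triethylsilyl)oxy]-4-{1-[(trifluoromethanesulfonyl)oxy]ethenyl}-7-oxabicyclo[4.1.0]heptan-2-one | C=C(OS(=O)(=O)C(F)(F)F)[C@@H]1C[C@@H]2O[C@]2(C)C(=O)[C@H]1O[Si](CC)(CC)CC | intermediate
18 | 2-methylbut-3-yn-2-ol | CC(C)(O)C#C | starting material
19 | (3E)-2-methyl-4-(tributylstannyl)but-3-en-2-ol | CCCC[Sn](CCCC)(CCCC)/C=C/C(C)(C)O | intermediate
20 | (1S,3S,4S,6S)-4-[(4E)-6-hydroxy-6-methyl-3-oxohepta-1,4-dien-2-yl]-1-methyl-3-[(triethylsilyl)oxy]-7-oxabicyclo[4.1.0]heptan-2-one | C=C(C(=O)/C=C/C(C)(C)O)[C@@H]1C[C@@H]2O[C@]2(C)C(=O)[C@H]1O[Si](CC)(CC)CC | intermediate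
21 | (1S,3S,4S,6S)-3-hydroxy-4-[(4E)-6-hydroxy-6-methyl-3-oxohepta-1,4-dien-2-yl]-1-methyl-7-oxabicyclo[4.1.0]heptan-2-one | C=C(C(=O)/C=C/C(C)(C)O)[C@@H]1C[C@@H]2O[C@]2(C)C(=O)[C@H]1O | intermediate
22 | (2E)-2-methylbut-2-enoyl chloride (tigloyl chloride) | C/C=C(\C)C(=O)Cl | starting material
23 | (1S,3S,4S,6S)-4-[(4E)-6-hydroxy-6-methyl-3-oxohepta-1,4-dien-2-yl]-1-methyl-2-oxo-7-oxabicyclo[4.1.0]heptan-3-yl (2E)-2-methylbut-2-enoate | C=C(C(=O)/C=C/C(C)(C)O)[C@@H]1C[C@@H]2O[C@]2(C)C(=O)[C@H]1OC(=O)/C(C)=C/C | target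

## Step count and risks

Total step count: 14. Longest linear sequence: 13 steps (steps 1–10 and 12–14); step 11 is a one-step side branch.

Steps most likely to fail:

1. Step 8 (key aldol). The 2-oxoaldehyde may be diverted by decarboxylative condensation with the amino acid or by ketol transposition, and facial control may erode if the catalyst is mismatched with the resident oxirane. The fallback sets out from 10 and comes back at 23; it runs the same ring closure one oxidation level lower at C-2, so that the acceptor is a plain α-silyloxy aldehyde and the acetyl group is later the only ketone. Compound 10 is silylated (Et3SiCl, imidazole) to the triethylsilyl ether F1. Ozonolysis with Me2S work-up gives the keto aldehyde F2. D-Proline in DMSO should close the ring to the hydroxy ketone F3. Tigloyl chloride 22 in pyridine gives the tiglate F4. KHMDS and the same triflimide give the enol triflate F5. Carbonylative Stille coupling with 19 gives the dienone F6. HF·pyridine frees the C-2 alcohol F7, and Dess–Martin oxidation then gives 23.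

2. Step 10 (enol triflate). Deprotonation may compete at C-3 of the ring ketone or at C-4, which would cause regioisomeric triflation, epimerisation or β-elimination of the silyloxy group. The fallback sets out from 15 and comes back at 17. The kinetic enolate is trapped as it forms (LDA premixed with Me3SiCl, THF, −78 °C) as the terminal trimethylsilyl enol ether F8, which can be freed from regioisomers. MeLi then regenerates the enolate regiospecifically as the lithium enolate F9, which is triflated with the same triflimide to 17.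

3. Step 7 (double ozonolysis). The enone may be over-oxidised or cleaved anomalously, and the tricarbonyl product may decompose during work-up. The fallback sets out from 11 and comes back at 12. Both alkenes are dihydroxylated (K2OsO4 cat., NMO, citric acid, t-BuOH/H2O) to the tetraol F10, and buffered NaIO4 in THF/H2O then cleaves both diols to 12.

Further compounds
F1 | step 8 | triethyl({3-methyl-1-[(2S,3S)-2-methyl-3-(3-methylbut-3-en-1-yl)oxiran-2-yl]but-2-en-1-yl}oxy)silane (triethylsilyl ether of 10, both C-1 epimers) | C=C(C)CC[C@@H]1O[C@]1(C)C(O[Si](CC)(CC)CC)C=C(C)C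
F2 | step 8 | 2-[(2S,3S)-2-methyl-3-(3-oxobutyl)oxiran-2-yl]-2-[(triethylsilyl)oxy]acetaldehyde (both C-2 epimers) | CC(=O)CC[C@@H]1O[C@]1(C)C(O[Si](CC)(CC)CC)C=O
F3 | step 8 | 1-{(1S,3S,4R,6S)-3-hydroxy-1-methyl-2-[(triethylsilyl)oxy]-7-oxabicyclo[4.1.0]heptan-4-yl}ethan-1-one (both C-2 epimers) | CC(=O)[C@@H]1C[C@@H]2O[C@]2(C)C(O[Si](CC)(CC)CC)[C@H]1O
F4 | step 8 | (1S,3S,4R,6S)-4-acetyl-1-methyl-2-[(triethylsilyl)oxy]-7-oxabicyclo[4.1.0]heptan-3-yl (2E)-2-methylbut-2-enoate (both C-2 epimers) | CC(=O)[C@@H]1C[C@@H]2O[C@]2(C)C(O[Si](CC)(CC)CC)[C@H]1OC(=O)/C(C)=C/C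
F5 | step 8 | (1S,3S,4R,6S)-1-methyl-2-[(triethylsilyl)oxy]-4-{1-[(trifluoromethanesulfonyl)oxy]ethenyl}-7-oxabicyclo[4.1.0]heptan-3-yl (2E)-2-methylbut-2-enoate (both C-2 epimers) | C=C(OS(=O)(=O)C(F)(F)F)[C@@H]1C[C@@H]2O[C@]2(C)C(O[Si](CC)(CC)CC)[C@H]1OC(=O)/C(C)=C/C
F6 | step 8 | (1S,3S,4S,6S)-4-[(4E)-6-hydroxy-6-methyl-3-oxohepta-1,4-dien-2-yl]-1-methyl-2-[(triethylsilyl)oxy]-7-oxabicyclo[4.1.0]heptan-3-yl (2E)-2-methylbut-2-enoate (both C-2 epimers) | C=C(C(=O)/C=C/C(C)(C)O)[C@@H]1C[C@@H]2O[C@]2(C)C(O[Si](CC)(CC)CC)[C@H]1OC(=O)/C(C)=C/C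
F7 | step 8 | (1R,3S,4S,6S)-2-hydroxy-4-[(4E)-6-hydroxy-6-methyl-3-oxohepta-1,4-dien-2-yl]-1-methyl-7-oxabicyclo[4.1.0]heptan-3-yl (2E)-2-methylbut-2-enoate (both C-2 epimers) | C=C(C(=O)/C=C/C(C)(C)O)[C@@H]1C[C@@H]2O[C@]2(C)C(O)[C@H]1OC(=O)/C(C)=C/C
F8 | step 10 | (1S,3S,4R,6S)-1-methyl-3-[(triethylsilyl)oxy]-4-{1-[(trimethylsilyl)oxy]ethenyl}-7-oxabicyclo[4.1.0]heptan-2-one | C=C(O[Si](C)(C)C)[C@@H]1C[C@@H]2O[C@]2(C)C(=O)[C@H]1O[Si](CC)(CC)CC
F9 | step 10 | lithium 1-[(1S,3S,4R,6S)-1-methyl-2-oxo-3-[(triethylsilyl)oxy]-7-oxabicyclo[4.1.0]heptan-4-yl]ethen-1-olate | [Li+].C=C([O-])[C@@H]1C[C@@H]2O[C@]2(C)C(=O)[C@H]1O[Si](CC)(CC)CC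
F10 | step 7 | 1-[(2S,3S)-3-(3,4-dihydroxy-3-methylbutyl)-2-methyloxiran-2-yl]-2,3-dihydroxy-3-methylbutan-1-one (diol diastereomers) | CC(O)(CO)CC[C@@H]1O[C@]1(C)C(=O)C(O)C(C)(C)O
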